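## Structural features

The target 14 is a chroman-4-one. Benzene ring A (C4a, C5, C6, C7, C8, C8a) is fused along C4a–C8a to dihydropyranone ring B (O1, C2, C3, C4, C4a, C8a). Ring A has a 1,2,4,5 pattern: O1 on C8a and the free OH on C6 are para (a hydroquinone monoether), Br is on C7 (ortho to that OH, para to the acyl-bearing C4a), and C5 and C8 carry H. The only stereocentre is C2, (S), a tetrasubstituted tertiary aryl ether carbon bonded to O1, C3H2, CH3 and the chain C1'H2–C2'H2–C3'H2–C4'(OH)(CH3)2. No neighbouring stereocentre can relay information to C2, and its two alkyl arms differ little close to the centre. Four points are fragile: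
- The O1–C2 bond is β to the C4 ketone, so an enolate at C3 can expel the C8a phenoxide and racemise C2 by retro-oxa-Michael/oxa-Michael.
- The C4' tertiary alcohol ionises in strong acid.
- The C7–Br bond is lost to zerovalent palladium, hydrogenolysis and halogen–metal exchange.
- The hydroquinone monoether is oxidisable.

The real difficulty is therefore the absolute configuration at C2, not the ring system. The key step exploits the fact that ring B is one carbon nucleophile away from aromaticity. With the chain removed from C2 and the C4 oxygen silylated, O1–C2–C3–C4–C4a–C8a becomes a flat 4-siloxybenzopyrylium cation whose only open electrophilic atom is C2. C1'–C2' of the chain can be carried as an alkyne, and the six-carbon alkynol is a catalogue compound.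

## Logic of the disconnections

**14 to 13.** The H on the C6 oxygen is replaced by silicon (O–Si bond). The skeleton is unchanged. The acidic, oxidisable phenol is thereby absent from every step that uses a silyl triflate, a copper acetylide or a hydrogenation catalyst. Demand: the unmasking must run without base, because O1–C2 is β to C4=O.

**13 to 12.** The C1'–C2' single bond is taken back to a triple bond. This puts an sp carbon on C2, which is the retron for an acetylide addition. Demand: the saturation must leave C7–Br, C4=O and the propargylic, then allylic, O1–C2 bond untouched.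

**12 to 7 and 9, through 11 and 10.** The C2–C1' bond is cut.
- In one sentence, the route is the enantioselective addition of a copper acetylide to C2 of the aromatic cation 10 made from flat, achiral 7.
- This is the only cut at C2 that leaves O1–C2 intact and turns ring B into an aromatic ring, so the stereocentre disappears completely from the precursor.
- Gain: a chiral tetrasubstituted ether becomes one planar bicycle and one six-carbon alkyne, and the step is also the fragment union.
- Demand: catalyst control of the face of C2, attack at C2 rather than C4, and C–C bond formation ahead of proton loss from the C2 methyl group.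

**9 to 8.** The O–Si bond on the C4' oxygen is cut. The free alcohol would consume silyl triflate and quench the acetylide. Demand: the group must fall off in the acidic work-up of the key step, so that no extra step is spent.

**7 to 6 to 5.** The O–Si bond and then the O–CH3 bond on the C6 oxygen are exchanged. The methyl ether is needed for the base and acid steps that build ring B. It cannot be removed at the end without harming C4'–OH and C2. Demand: the exchange is done on the flat, robust bicycle, where a hard Lewis acid has nothing to damage.

**5 to 3, through 4.** O1–C2 and C2–C3 of ring B are cut. Here C2 is trigonal, so these classical bonds carry no stereochemical burden. Gain: ring B is reduced to a two-carbon ester. Demand: C-acylation of the methyl ketone in the presence of the free ortho phenol.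

**3 to 1, through 2.** C4–C4a and the O–CH3 bond on the future O1 are cut. The 1,2,4,5 pattern of ring A is the natural outcome of electrophilic substitution on 1. Gain: a commercial arene that already carries Br and both oxygens. Demand: acylation para to Br, and cleavage of only the methyl ether ortho to the new ketone.

## Other disconnections considered

**Alternative 1:** (the first that comes to mind) cut O1–C2 and C2–C3 of ring B in the target itself.
- Forward key step: pyrrolidine-mediated Kabbe condensation of 3 with 6-hydroxy-6-methylheptan-2-one A1. It runs through the β,β-dialkyl enone A2, whose phenol closes ring B by 6-endo-trig oxa-Michael addition to the racemic methyl ether A3.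
- Ground: C2 is created by a reversible addition to a trigonal carbon whose two substituents are CH3 and CH2R, which gives a catalyst no handle to tell them apart.
- The E and Z forms of A2 interconvert through the dienamine and lead to opposite enantiomers.
- Reversibility drains any kinetic preference towards the racemate.
- This is the shortest way to racemic material, but it leaves the only real problem to a resolution.

**Alternative 2:** cut O1–C8a.
- The stereocentre would be bought as a tertiary alcohol. Sharpless epoxidation and reductive opening of an allylic alcohol would give the diol A4, which is elaborated to the β-hydroxy ketone A5.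
- Forward key step: intramolecular SNAr of the tertiary alkoxide on the C8a–F bond, activated by the ortho ketone, to give A6.
- Ground: the alkoxide of A5 is a tertiary aldolate and can break C2–C3 by retro-aldol under the very conditions of the ring closure.
- C7–Br is para to the ketone and is itself activated for substitution.
- A tetrasubstituted fluoroarene has to be made separately.
- The chain alkene still needs a late hydration and the methyl ether a late cleavage.
- The linear sequence would be longer and the strategy is a conventional chiral-building-block approach.

**Alternative 3:** cut C4a–C8a and C5–C6, so that ring A is built from open precursors.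
- Forward key step: intramolecular Diels–Alder reaction of the 2-alkoxyfuran with the tethered ynone in A7, then opening of the oxygen bridge and proton loss to give A8. The cycloaddition itself would place O1 (C8a), OH (C6), Br (C7) and the acyl group (C4a), and it is electronically matched.
- Ground: the risk moves from the key step to its precursor.
- No well-precedented way joins a tertiary alkoxide to an unactivated bromofuran.
- A 2-(tert-alkoxy)furan is a ketene-acetal-like ether that collapses to a butenolide and a tertiary cation on the slightest protonation.
- C2 would still have to be bought separately as in alternative 2, so the plan is longer and does not address the stereocentre.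

Key step: step 6

Remark: locants are those of chroman-4-one (O1 to C8a) and C1' to C4' for the chain. The sense of induction of the bis(oxazoline) ligand on a 2-methyl cation cannot be derived safely from first principles, so the route is written for the ligand antipode that sends the acetylide to the Si face of C2 (O1 > C3 > CH3); both antipodes are commercial.

## Steps

Step 1
Reactants: 1 2-bromo-1,4-dimethoxybenzene
Product: 3 1-(4-bromo-2-hydroxy-5-methoxyphenyl)ethan-1-one, via dimethoxy ketone 2 (not isolated)
Conditions: AcCl (1.2 equiv), AlCl3 (2.5 equiv), CH2Cl2, 0 °C to reflux; then ice, 1 M HCl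
Reagents that add atoms: acetyl chloride, CC(=O)Cl
Why: Friedel–Crafts acylation at the only unhindered position that is ortho to an OMe group and para to Br, which gives the 1,2,4,5 pattern of ring A. AlCl3 chelated between the new ketone and the ortho OMe then lets chloride cleave only that methyl ether (chelation-controlled demethylation), while the remote OMe stays.

Step 2
Reactants: 3 1-(4-bromo-2-hydroxy-5-methoxyphenyl)ethan-1-one
Product: 5 7-bromo-6-methoxy-2-methyl-4H-chromen-4-one, via 1,3-diketone 4 (not isolated)
Conditions: NaH (4 equiv), EtOAc (5 equiv), THF, reflux; 1 M HCl quench; crude 4, conc. HCl (cat.), AcOH, 100 °C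
Reagents that add atoms: ethyl acetate, CCOC(C)=O
Why: Crossed Claisen condensation of the phenoxide/enolate dianion with ethyl acetate forms C2–C3. Acid-catalysed cyclodehydration (phenol onto the distal ketone, loss of water) forms O1–C2 and gives the aromatic chromone; aryl bromide and methyl ether are inert.

Step 3
Reactants: 5 7-bromo-6-methoxy-2-methyl-4H-chromen-4-one
Product: 6 7-bromo-6-hydroxy-2-methyl-4H-chromen-4-one
Conditions: BBr3 (3 equiv), CH2Cl2, −78 °C to rt; then H2O
Reagents that add atoms: none
Why: Lewis acid cleavage of an aryl methyl ether, with extra BBr3 to cover coordination to the chromone carbonyl. It is placed here because 5 has no stereocentre, no tertiary alcohol and no retro-oxa-Michael pathway.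

Step 4
Reactants: 6 7-bromo-6-hydroxy-2-methyl-4H-chromen-4-one
Product: 7 7-bromo-6-[(tert-butyldimethylsilyl)oxy]-2-methyl-4H-chromen-4-one
Conditions: TBSCl (1.3 equiv), imidazole (2.5 equiv), DMF, rt
Reagents that add atoms: tert-butyldimethylsilyl chloride, CC(C)(C)[Si](C)(C)Cl
Why: Standard imidazole-promoted silylation of a phenol. The aryl silyl ether tolerates silyl triflate, amine, dilute acid and hydrogenation, and is later removed under non-basic fluoride conditions.

Step 5
Reactants: 8 2-methylpent-4-yn-2-ol
Product: 9 trimethyl[(2-methylpent-4-yn-2-yl)oxy]silane
Conditions: TMSCl (1.3 equiv), imidazole (2 equiv), CH2Cl2, 0 °C to rt; distillation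
Reagents that add atoms: trimethylsilyl chloride, C[Si](C)(C)Cl
Why: Standard silylation of a tertiary alcohol, so that it neither consumes TBSOTf nor protonates the copper acetylide in step 6. The trimethylsilyl group is chosen because it is shed in the acidic work-up of that step.

Step 6
Reactants: 7 7-bromo-6-[(tert-butyldimethylsilyl)oxy]-2-methyl-4H-chromen-4-one; 9 trimethyl[(2-methylpent-4-yn-2-yl)oxy]silane
Product: 12 (R)-7-bromo-6-[(tert-butyldimethylsilyl)oxy]-2-(4-hydroxy-4-methylpent-1-yn-1-yl)-2-methylchroman-4-one, via 4-siloxybenzopyrylium triflate 10 (not isolated), via silyl enol ether adduct 11 (not isolated)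
Conditions: 7, TBSOTf (1.3 equiv), toluene, rt, 1 h; then CuI (10 mol %), 2,2'-(propane-2,2-diyl)bis(4-phenyl-4,5-dihydrooxazole) (Ph-BOX, 12 mol %, antipode as in the remark), 9 (1.5 equiv), iPr2NEt (1.5 equiv, slow addition), toluene, −30 °C, dark; then 2 M HCl, THF, 0 °C
Reagents that add atoms: tert-butyldimethylsilyl trifluoromethanesulfonate, CC(C)(C)[Si](C)(C)OS(=O)(=O)C(F)(F)F (its atoms stand in 10 and 11 and are gone in 12)
Why: TBSOTf silylates the C4 oxygen of 7 and turns ring B into the aromatic cation 10, whose acceptor orbital sits on C2 and C4; C4 is blocked and deactivated by its siloxy donor, so C2 is the only site open to a carbon nucleophile. CuI/bis(oxazoline) binds 9 side-on, iPr2NEt removes the acidified alkyne proton, and the chiral monovalent copper acetylide attacks C2 in an irreversible, enantio-determining outer-sphere step to give the neutral enol silane 11, which dilute acid hydrolyses (enol silane and trimethylsilyl ether) to 12. The closest known reaction type is the copper/bis(oxazoline)-catalysed enantioselective alkynylation of 2-substituted 4-siloxybenzopyrylium triflates, which forms tertiary ether stereocentres. No ring is closed: the step dearomatises ring B and joins the chain through C2–C1'. The one new stereocentre C2 is controlled by the catalyst alone, since 10 is planar and achiral; the aryl groups of the ligand stack on ring A and orient the cation in the ion pair, so that the acetylide reaches the Si face and gives (R)-11 and (R)-12, which have the spatial arrangement of (S)-14. A rod-shaped sp nucleophile is the carbon nucleophile best able to build a tetrasubstituted centre next to CH3, and it is exactly C1' of the chain. The step needs addition to win over proton loss from C2–CH3: that proton transfer is reversible because the ammonium triflate re-protonates the methylene base, whereas C–C bond formation is not, and low temperature with slow addition of base keeps the methylene base scarce; C7–Br is inert to monovalent copper at this temperature. As an enol silane, 11 cannot undergo retro-oxa-Michael, so the configuration is locked until the mild hydrolysis.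

Step 7
Reactants: 12 (R)-7-bromo-6-[(tert-butyldimethylsilyl)oxy]-2-(4-hydroxy-4-methylpent-1-yn-1-yl)-2-methylchroman-4-one
Product: 13 (S)-7-bromo-6-[(tert-butyldimethylsilyl)oxy]-2-(4-hydroxy-4-methylpentyl)-2-methylchroman-4-one
Conditions: H2 (1 atm), 10% Pd/C, Ph2S (catalyst poison), EtOAc, rt
Reagents that add atoms: none
Why: Heterogeneous hydrogenation of the alkyne to the alkane over sulfide-poisoned palladium, a system known to spare aryl halides and aryl ketones; the poison should also suppress cleavage of the allylic O1–C2 bond at the alkene stage. C2 is not touched, and its descriptor changes from R to S only because C1' drops below C3 in priority.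

Step 8
Reactants: 13 (S)-7-bromo-6-[(tert-butyldimethylsilyl)oxy]-2-(4-hydroxy-4-methylpentyl)-2-methylchroman-4-one
Product: 14 (S)-7-bromo-6-hydroxy-2-(4-hydroxy-4-methylpentyl)-2-methylchroman-4-one
Conditions: KHF2 (2 equiv), MeOH, rt
Reagents that add atoms: none
Why: Fluoride cleavage of a phenolic silyl ether in a weakly acidic medium. No C3 enolate can form, so C2 is not racemised, and the tertiary alcohol, ketone and aryl bromide are inert.

## Compound list

1 | 2-bromo-1,4-dimethoxybenzene | COc1ccc(OC)c(Br)c1 | starting material
2 | 1-(4-bromo-2,5-dimethoxyphenyl)ethan-1-one | CC(=O)c1cc(OC)c(Br)cc1OC | intermediate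
3 | 1-(4-bromo-2-hydroxy-5-methoxyphenyl)ethan-1-one | CC(=O)c1cc(OC)c(Br)cc1O | intermediate
4 | 1-(4-bromo-2-hydroxy-5-methoxyphenyl)butane-1,3-dione | CC(=O)CC(=O)c1cc(OC)c(Br)cc1O | intermediate
5 | 7-bromo-6-methoxy-2-methyl-4H-chromen-4-one | Cc1cc(=O)c2cc(OC)c(Br)cc2o1 | intermediate
6 | 7-bromo-6-hydroxy-2-methyl-4H-chromen-4-one | Cc1cc(=O)c2cc(O)c(Br)cc2o1 | intermediate
7 | 7-bromo-6-[(tert-butyldimethylsilyl)oxy]-2-methyl-4H-chromen-4-one | Cc1cc(=O)c2cc(O[Si](C)(C)C(C)(C)C)c(Br)cc2o1 | intermediate
8 | 2-methylpent-4-yn-2-ol | C#CCC(C)(C)O | starting material
9 | trimethyl[(2-methylpent-4-yn-2-yl)oxy]silane | C#CCC(C)(C)O[Si](C)(C)C | intermediate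
10 | 7-bromo-4,6-bis[(tert-butyldimethylsilyl)oxy]-2-methylchromenylium trifluoromethanesulfonate | Cc1cc(O[Si](C)(C)C(C)(C)C)c2cc(O[Si](C)(C)C(C)(C)C)c(Br)cc2[o+]1.[O-]S(=O)(=O)C(F)(F)F | intermediate
11 | (R)-7-bromo-4,6-bis[(tert-butyldimethylsilyl)oxy]-2-methyl-2-{4-methyl-4-[(trimethylsilyl)oxy]pent-1-yn-1-yl}-2H-chromene | C[Si](C)(C)OC(C)(C)CC#C[C@@]1(C)C=C(O[Si](C)(C)C(C)(C)C)c2cc(O[Si](C)(C)C(C)(C)C)c(Br)cc2O1 | intermediate
12 | (R)-7-bromo-6-[(tert-butyldimethylsilyl)oxy]-2-(4-hydroxy-4-methylpent-1-yn-1-yl)-2-methylchroman-4-one | CC(C)(O)CC#C[C@@]1(C)CC(=O)c2cc(O[Si](C)(C)C(C)(C)C)c(Br)cc2O1 | intermediate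
13 | (S)-7-bromo-6-[(tert-butyldimethylsilyl)oxy]-2-(4-hydroxy-4-methylpentyl)-2-methylchroman-4-one | CC(C)(O)CCC[C@@]1(C)CC(=O)c2cc(O[Si](C)(C)C(C)(C)C)c(Br)cc2O1 | intermediate
14 | (S)-7-bromo-6-hydroxy-2-(4-hydroxy-4-methylpentyl)-2-methylchroman-4-one | CC(C)(O)CCC[C@@]1(C)CC(=O)c2cc(O)c(Br)cc2O1 | target

## Step count and least certain steps

Total step count: 8. Longest linear sequence: 7 (steps 1, 2, 3, 4, 6, 7, 8).

**Step 6 (key step).**
- The most likely failure is proton loss from the C2 methyl group of the cation outrunning C–C bond formation. The resulting methylene base would then self-condense with remaining cation.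
- The second risk is poor facial selectivity. CH3 gives the catalyst less to hold than the electron-withdrawing C2 substituents on which this reaction type is best established, and an aliphatic alkyne adds no stacking contact.
- Fallback (resolution with recycling instead of asymmetric C–C bond formation): it sets out from 3. BBr3 cleaves the remaining methyl ether to 1-(4-bromo-2,5-dihydroxyphenyl)ethan-1-one F1.
- Pyrrolidine-mediated Kabbe condensation of this ketone with the purchasable hydroxyketone A1 gives racemic 7-bromo-6-hydroxy-2-(4-hydroxy-4-methylpentyl)-2-methylchroman-4-one F2.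
- Preparative chromatography on a chiral stationary phase separates 14 from (R)-7-bromo-6-hydroxy-2-(4-hydroxy-4-methylpentyl)-2-methylchroman-4-one F3. The latter can be re-equilibrated to the racemate with pyrrolidine (retro-oxa-Michael/oxa-Michael) and recycled.
- The fallback comes back to the route at 14.

**Step 7.**
- Likely failures are hydrodebromination at C7, hydrogenolysis of the O1–C2 bond while it is allylic, or stalling at the hindered cis-alkene on the poisoned catalyst.
- Fallback (metal-free concerted hydrogen transfer instead of a metal surface): it sets out from 12. Diimide generated from 2-nitrobenzenesulfonohydrazide and Et3N in CH2Cl2 at rt reduces the alkyne through (R,Z)-7-bromo-6-[(tert-butyldimethylsilyl)oxy]-2-(4-hydroxy-4-methylpent-1-en-1-yl)-2-methylchroman-4-one F4.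
- A further charge of reagent completes the reduction, and the fallback comes back at 13. Diimide has no pathway for C–Br or C–O cleavage.

**Step 2.**
- Likely failures are self-condensation of ethyl acetate consuming the base, and sluggish C-acylation of the poorly nucleophilic dianion.
- Fallback (intramolecular acyl transfer instead of an intermolecular Claisen condensation): it sets out from 3. Ac2O/pyridine gives 2-acetyl-5-bromo-4-methoxyphenyl acetate F5.
- KOt-Bu in THF then induces the Baker–Venkataraman O-to-C acyl shift to 4, where the fallback comes back to the route. 4 is cyclised to 5 as written.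

**Step 8.**
- The likely failure is erosion of enantiopurity by retro-oxa-Michael ring opening if the medium turns basic (fluoride acting as base, build-up of phenoxide), or slow cleavage next to the ortho bromine.
- Fallback (no persistent phenol protecting group, so no deprotection on the configurationally labile chromanone): it sets out from 6. TMSCl/Et3N gives 7-bromo-2-methyl-6-[(trimethylsilyl)oxy]-4H-chromen-4-one F6, which is used crude under the conditions of step 6 with 9.
- The acidic work-up strips all silyl groups and gives (R)-7-bromo-6-hydroxy-2-(4-hydroxy-4-methylpent-1-yn-1-yl)-2-methylchroman-4-one F7.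
- Hydrogenation of F7 under the conditions of step 7 comes back at 14.

## Further compounds

F1 | step 6 | 1-(4-bromo-2,5-dihydroxyphenyl)ethan-1-one | CC(=O)c1cc(O)c(Br)cc1O
F2 | step 6 | racemic 7-bromo-6-hydroxy-2-(4-hydroxy-4-methylpentyl)-2-methylchroman-4-one | CC(C)(O)CCCC1(C)CC(=O)c2cc(O)c(Br)cc2O1
F3 | step 6 | (R)-7-bromo-6-hydroxy-2-(4-hydroxy-4-methylpentyl)-2-methylchroman-4-one | CC(C)(O)CCC[C@]1(C)CC(=O)c2cc(O)c(Br)cc2O1
F4 | step 7 | (R,Z)-7-bromo-6-[(tert-butyldimethylsilyl)oxy]-2-(4-hydroxy-4-methylpent-1-en-1-yl)-2-methylchroman-4-one | CC(C)(O)C/C=C\[C@@]1(C)CC(=O)c2cc(O[Si](C)(C)C(C)(C)C)c(Br)cc2O1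
F5 | step 2 | 2-acetyl-5-bromo-4-methoxyphenyl acetate | CC(=O)Oc1cc(Br)c(OC)cc1C(C)=O
F6 | step 8 | 7-bromo-2-methyl-6-[(trimethylsilyl)oxy]-4H-chromen-4-one | Cc1cc(=O)c2cc(O[Si](C)(C)C)c(Br)cc2o1
F7 | step 8 | (R)-7-bromo-6-hydroxy-2-(4-hydroxy-4-methylpent-1-yn-1-yl)-2-methylchroman-4-one | CC(C)(O)CC#C[C@@]1(C)CC(=O)c2cc(O)c(Br)cc2O1
A1 | alternative 1 | 6-hydroxy-6-methylheptan-2-one | CC(=O)CCCC(C)(C)O
A2 | alternative 1 | (E)-1-(4-bromo-2-hydroxy-5-methoxyphenyl)-7-hydroxy-3,7-dimethyloct-2-en-1-one | CC(C)(O)CCC/C(C)=C/C(=O)c1cc(OC)c(Br)cc1O
A3 | alternative 1 | racemic 7-bromo-2-(4-hydroxy-4-methylpentyl)-6-methoxy-2-methylchroman-4-one | CC(C)(O)CCCC1(C)CC(=O)c2cc(OC)c(Br)cc2O1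
A4 | alternative 2 | (S)-3,7-dimethyloct-6-ene-1,3-diol | CC(C)=CCC[C@@](O)(C)CCO
A5 | alternative 2 | (S)-1-(4-bromo-2-fluoro-5-methoxyphenyl)-3-hydroxy-3,7-dimethyloct-6-en-1-one | CC(C)=CCC[C@@](O)(C)CC(=O)c1cc(OC)c(Br)cc1F
A6 | alternative 2 | (S)-7-bromo-6-methoxy-2-methyl-2-(4-methylpent-3-en-1-yl)chroman-4-one | CC(C)=CCC[C@@]1(C)CC(=O)c2cc(OC)c(Br)cc2O1
A7 | alternative 3 | (S)-5-[(4-bromofuran-2-yl)oxy]-5,9-dimethyldec-8-en-1-yn-3-one | C#CC(=O)C[C@](C)(CCC=C(C)C)Oc1cc(Br)co1
A8 | alternative 3 | (S)-7-bromo-6-hydroxy-2-methyl-2-(4-methylpent-3-en-1-yl)chroman-4-one | CC(C)=CCC[C@@]1(C)CC(=O)c2cc(O)c(Br)cc2O1
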